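## The problem

Atom numbers follow the acid chain: C1 is the carboxyl carbon, C3 the hemiketal carbon (bearing O2), C6 the carbon bearing O1, and C16 the benzylic CH2.

Target 30 is a 1,2-dioxane (O1–O2–C3–C4–C5–C6) whose C3 is a peroxy hemiketal carrying the acetic acid arm C1–C2. C4 and C6 carry methyl groups, and C6 also carries the chain C7–C16, with a third methyl on C8 and a terminal phenyl. The chain is simple, so the task is a late, mild construction of the O–O ring and four stereocentres (C3, C4, C6, C8). C3 can be left to equilibrium: the hemiketal opens and closes, and the required isomer is the chair with axial (anomeric) OH and equatorial CH2CO2H, C4 methyl and C6 chain. C4 and C8 are 1,5-related across C6 and cannot control each other, so both must be brought in enantiopure. C6 is the hard centre: a fully substituted carbon bearing O, CH3 and two CH2 groups, whose faces are told apart in an open chain only by one remote methyl on each side. The O–O bond rules out catalytic hydrogenation, phosphines, low-valent metals and carbanions that can reach oxygen, and the hemiketal is in equilibrium with an enolisable hydroperoxy β-keto acid, so base should be kept away from it. The feature to exploit is that C4 and C8 carry syn methyls on either side of C6, while C3 (a ketone once the hemiketal is opened) and C9 (an aldehyde carbon before the tail is attached) are the two halves of a cleaved C3=C9 double bond. With that bond in place, C3–C4–C5–C6–C7–C8–C9 is a cycloheptene in which C5 and C7 are ring atoms, the methyls are cis and the two faces of C6 differ.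

## Retrosynthesis

**30 ⇒ 28.** The O2–C3 hemiketal bond is cut and the three acid-labile groups are put back: 28 is an open chain with C6–OOSiEt3, C3 as the silyl enol ether of the β-keto ester, and a tert-butyl ester. A methyl ester saponified last was rejected, because hydroxide would meet a hemiketal that opens to an enolisable hydroperoxy keto ester. The forward step must remove three groups with acid, close the ring and let C3 settle thermodynamically.

**28 ⇒ 27 ⇒ 23 + 25.** The tail is cut at C9–C10, as a C9=C10 alkene (27) made by Wittig olefination of aldehyde 23 with the ylide from 25, then reduced by diimide. Cuts at C8–C9 or C10–C11 would need sp3–sp3 organometallic couplings that the O–O bond does not tolerate. An aldehyde at C9 is exactly what ring cleavage supplies.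

**23 ⇒ 22 ⇒ 20.** The enol silyl ether 23 comes from keto aldehyde 22. Reconnecting C3 and C9 of 22 as a double bond gives cycloheptene 20. This deliberate extra bond turns the open-chain C6 problem into a ring problem. Forward, ozonolysis must cleave the only C=C bond without touching the silyl peroxide.

**20 ⇒ 19 ⇒ 18.** The C6–O1 bond is cut to the exocyclic alkene 19 (hydrogen atom transfer, O2 capture, silylation), and the methylidene to ketone 18. Adding a methyl nucleophile to 18 was rejected: it gives a tertiary alcohol that cannot be turned into a hydroperoxide with retention. The radical route builds the O–O bond directly on the ring.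

**18 ⇒ 17.** The C3=C9 bond is cut by ring-closing metathesis (key step). Closing the ring by enolate chemistry at C5 or C7 would put the neighbouring centres at risk, whereas metathesis is neutral and uses two terminal alkenes. Dienone 17 is acyclic and holds only C4 and C8.

**17 ⇒ 15 + 6 (via 16).** The C5–C6 acyl–alkyl bond is cut to thioester 6 and the alkylzinc reagent 16 from iodide 15. Double alkylation of an acyl-anion equivalent at C6 was the neighbouring option. It needs strong base and two substitutions on β-branched iodides, one of which carries a base-sensitive deconjugated ester. The palladium-catalysed acyl coupling is neutral and ester-tolerant.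

**15 ⇒ 13 ⇒ 12 ⇒ 10 ⇒ 7.** The C2–C3 bond is cut to enol triflate 12 and a zinc ester enolate, which places the double bond out of conjugation from the start. Triflate 12 comes from methyl ketone 10 and this from hydroxy ester 7, whose ester carbon becomes C3 and whose CH2OH becomes C5. C4 is thus taken from the chiral pool.

**6 ⇒ 5 ⇒ 4 ⇒ 1 + 2.** The C8–C9 bond is cut by auxiliary-controlled conjugate addition of a vinyl copper reagent to imide 4, made from oxazolidinone 1 and acid chloride 2. This sets C8 in the sense opposite to C4, as the syn methyl array requires.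

## Roads not taken

**Alternative 1:** The cut is C4=C5 inside the future dioxane, with the O–O bond as tether. The mixed peroxyketal A2 would be closed by a ruthenium alkylidene catalyst to the 3,6-dihydro-1,2-dioxine A1, with loss of ethene.
- Merits: the peroxide ring is made directly and convergently, and both oxygenated quaternary carbons are in place before cyclisation. In ring-forming economy it is better than the chosen plan, which builds and destroys a carbocycle.
- Weak points: A2 needs a tertiary allylic hydroperoxide of defined C6 configuration, which is the same C6 problem with no template. C3 is fixed in an acyclic ketal that cannot equilibrate. C4 must then be set by reducing a trisubstituted ring alkene next to O–O, where hydrogenation is excluded and diimide is poor.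
- Comparison: the chosen plan has more steps, but it takes C4 from the chiral pool and gives C6 a rational handle.

**Alternative 2:** The same kind of seven-membered template is reached by cutting C4–C5 and C7–C8 together. The oxyallyl cation from A4 (with an iron carbonyl) adds to diene A5, and reductive debromination gives the meso cycloheptenone A3.
- Merits: the cis methyls follow from the cycloaddition geometry, and the template arrives in one or two steps from bulk chemicals. The chosen plan needs twelve steps to reach 18, so on this point Alternative 2 is clearly better.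
- Weak points: A3 is meso and both alkene carbons are CH. Ozonolysis after C6 functionalisation would give two enantiotopic aldehydes. They would have to be differentiated enantioselectively, and one of them extended and oxidised to the β-keto ester, all in the presence of the O–O bond.
- Comparison: the chosen plan carries the acetate arm on C3 through the ring closure. Ozonolysis then gives ketone and aldehyde already differentiated, and the absolute configuration is fixed from the first steps.

**Alternative 3:** Three ring bonds are cut at once (C4–C5, C6–O1, O2–C3). The C4 radical from A7 adds to the CH2 terminus of A8, the tertiary C6 radical captures dioxygen, and the hydroperoxide closes on the C3 ketone to give A6, one ester hydrolysis from 30.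
- Merits: it is by far the shortest route and makes the whole ring in one step. C3, and through ring–chain equilibration probably C4, would end up thermodynamically correct.
- Weak points: the C6 radical is 1,3 to C8 in an open chain and cannot be controlled, so two C6 epimers differing only in a remote relationship are expected. Radical reduction, telomerisation and bromine transfer compete with O2 capture.
- Comparison: if the epimers could be separated, this would be the better route for material supply. The chosen plan accepts about twice the step count in exchange for a designed control element at C6.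

Key step: step 12

Assumption: the C2=C3 geometry of the silyl enol ether in 23, 27 and 28 is not controlled and is left undefined, since this double bond is hydrolysed in step 20.

## Route

Step 1
Reactants: 1 4-benzyloxazolidin-2-one as a single enantiomer; 2 (E)-but-2-enoyl chloride
Product: 4 4-benzyl-3-[(E)-but-2-enoyl]oxazolidin-2-one, via lithium oxazolidinide 3 (not isolated)
Conditions: n-BuLi, THF, −78 °C; then 2, −78 → 0 °C
Reagents that add atoms: none
Why: N-acylation of a lithiated oxazolidinone with an acid chloride is the standard entry to N-enoyl imides; the low temperature prevents conjugate addition of the amide anion.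

Step 2
Reactants: 4 4-benzyl-3-[(E)-but-2-enoyl]oxazolidin-2-one
Product: 5 4-benzyl-3-[(S)-3-methylpent-4-enoyl]oxazolidin-2-one
Conditions: CH2=CHMgBr, CuBr·SMe2, THF/Me2S, −78 → −20 °C
Reagents that add atoms: vinylmagnesium bromide, C=C[Mg]Br
Why: Copper-mediated conjugate addition of the vinyl Grignard reagent to the magnesium-chelated s-cis imide occurs on the face opposite the benzyl group; the enantiomer of the auxiliary is chosen to give the (S) β-methyl centre that becomes C8.

Step 3
Reactants: 5 4-benzyl-3-[(S)-3-methylpent-4-enoyl]oxazolidin-2-one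
Product: 6 S-ethyl (S)-3-methylpent-4-enethioate
Conditions: EtSH, n-BuLi (LiSEt), THF, 0 °C
Reagents that add atoms: ethanethiol, CCS
Why: Thiolate attacks the exocyclic imide carbonyl (auxiliary cleavage by transthioesterification) and gives the thioester needed for acyl cross-coupling without touching the β-stereocentre; auxiliary 1 is recovered.

Step 4
Reactants: 7 methyl (R)-3-hydroxy-2-methylpropanoate
Product: 8 methyl (R)-3-[(tert-butyldimethylsilyl)oxy]-2-methylpropanoate
Conditions: t-BuMe2SiCl, imidazole, CH2Cl2, 0 °C → rt
Reagents that add atoms: tert-butyldimethylsilyl chloride, CC(C)(C)[Si](C)(C)Cl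
Why: Silylation of a primary alcohol; the α-stereocentre of the ester is not involved.

Step 5
Reactants: 8 methyl (R)-3-[(tert-butyldimethylsilyl)oxy]-2-methylpropanoate
Product: 9 (R)-3-[(tert-butyldimethylsilyl)oxy]-N-methoxy-N,2-dimethylpropanamide
Conditions: MeNH(OMe)·HCl, i-PrMgCl, THF, −20 → 0 °C
Reagents that add atoms: N,O-dimethylhydroxylamine hydrochloride, CNOC.Cl
Why: Weinreb amide formation by aminolysis of the ester with the chloromagnesium amide; the hindered Grignard base does not epimerise the α-centre at this temperature.

Step 6
Reactants: 9 (R)-3-[(tert-butyldimethylsilyl)oxy]-N-methoxy-N,2-dimethylpropanamide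
Product: 10 (R)-4-[(tert-butyldimethylsilyl)oxy]-3-methylbutan-2-one
Conditions: MeMgBr, THF, 0 °C
Reagents that add atoms: methylmagnesium bromide, C[Mg]Br
Why: Grignard addition to a Weinreb amide stops at the chelated tetrahedral adduct, so the methyl ketone appears only on work-up and the α-methyl centre is kept.

Step 7
Reactants: 10 (R)-4-[(tert-butyldimethylsilyl)oxy]-3-methylbutan-2-one
Product: 12 (R)-4-[(tert-butyldimethylsilyl)oxy]-3-methylbut-1-en-2-yl trifluoromethanesulfonate, via potassium enolate 11 (not isolated)
Conditions: KN(SiMe3)2 added to 10 and PhNTf2, THF, −78 °C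
Reagents that add atoms: N-phenylbis(trifluoromethanesulfonimide), O=S(=O)(N(c1ccccc1)S(=O)(=O)C(F)(F)F)C(F)(F)F
Why: Kinetic deprotonation of a methyl sec-alkyl ketone by a bulky amide takes a methyl proton, and immediate O-sulfonylation gives the 1,1-disubstituted enol triflate before the enolate can equilibrate toward the stereocentre.

Step 8
Reactants: 12 (R)-4-[(tert-butyldimethylsilyl)oxy]-3-methylbut-1-en-2-yl trifluoromethanesulfonate
Product: 13 tert-butyl (S)-5-[(tert-butyldimethylsilyl)oxy]-4-methyl-3-methylidenepentanoate
Conditions: BrZnCH2CO2t-Bu (from BrCH2CO2t-Bu and Zn), Pd(PPh3)4 (5 mol %), THF, 60 °C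
Reagents that add atoms: tert-butyl bromoacetate (used as its zinc enolate), CC(C)(C)OC(=O)CBr
Why: Negishi-type coupling of a Reformatsky reagent with an alkenyl triflate under zerovalent palladium catalysis forms the C2–C3 bond and leaves the alkene out of conjugation; the descriptor changes from R to S only because the CIP priorities change.

Step 9
Reactants: 13 tert-butyl (S)-5-[(tert-butyldimethylsilyl)oxy]-4-methyl-3-methylidenepentanoate
Product: 14 tert-butyl (S)-5-hydroxy-4-methyl-3-methylidenepentanoate
Conditions: HF·pyridine, pyridine, THF, 0 °C → rt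
Reagents that add atoms: none
Why: Buffered fluoride desilylation; the tert-butyl ester resists both cleavage and δ-lactonisation, and the deconjugated alkene sees no base.

Step 10
Reactants: 14 tert-butyl (S)-5-hydroxy-4-methyl-3-methylidenepentanoate
Product: 15 tert-butyl (S)-5-iodo-4-methyl-3-methylidenepentanoate
Conditions: I2, PPh3, imidazole, CH2Cl2, 0 °C
Reagents that add atoms: iodine, II
Why: Appel-type iodination of a primary alcohol by SN2 displacement of the alkoxyphosphonium ion; the adjacent stereocentre is not involved.

Step 11
Reactants: 15 tert-butyl (S)-5-iodo-4-methyl-3-methylidenepentanoate; 6 S-ethyl (S)-3-methylpent-4-enethioate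
Product: 17 tert-butyl (4R,8S)-4,8-dimethyl-3-methylidene-6-oxodec-9-enoate, via alkylzinc iodide 16 (not isolated)
Conditions: Zn dust (activated with BrCH2CH2Br and Me3SiCl), THF, 40 °C; then 6, PdCl2(PPh3)2 (5 mol %), toluene, rt
Reagents that add atoms: none
Why: Fukuyama coupling: zinc inserts into the primary C–I bond to give an ester-tolerant alkylzinc iodide, which transmetallates to the acylpalladium species from the thioester; the ketone forms without over-addition, without base, and without touching either stereocentre or alkene.

Step 12
Reactants: 17 tert-butyl (4R,8S)-4,8-dimethyl-3-methylidene-6-oxodec-9-enoate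
Product: 18 tert-butyl 2-[(3S,7R)-3,7-dimethyl-5-oxocyclohept-1-en-1-yl]acetate
Conditions: second-generation Grubbs catalyst RuCl2(=CHPh)(H2IMes)(PCy3) (5 mol %), 1,4-benzoquinone (10 mol %), CH2Cl2 (0.002 M), 40 °C
Reagents that add atoms: none
Why: The catalyst benzylidene exchanges first with the monosubstituted C9 vinyl group; the C9 ruthenium alkylidene then adds across the 1,1-disubstituted C3 methylidene to a ruthenacyclobutane, whose cycloreversion gives the C3=C9 bond and a ruthenium methylidene, with ethene lost irreversibly. The closest known reaction type is ring-closing metathesis of one mono- and one 1,1-disubstituted terminal alkene to a trisubstituted cycloheptene with NHC–ruthenium catalysts in the presence of ketones and esters. The ring closes as a seven-membered carbocycle with the new double bond endocyclic and necessarily Z; the sp2 ketone carbon and the two branch points lower the entropic cost. No stereocentre is formed: C4 and C8 are allylic but untouched under these neutral conditions, and the cis methyl relationship in 18 is already encoded in the (4R,8S) configuration of 17. The step needs chemoselectivity for the two terminal alkenes and ring closure over oligomerisation. The first is secured because ketone and ester are inert to the alkylidene and no third alkene is present; the second by high dilution. Benzoquinone suppresses ruthenium hydrides that could move the vinyl double bond toward C8.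

Step 13
Reactants: 18 tert-butyl 2-[(3S,7R)-3,7-dimethyl-5-oxocyclohept-1-en-1-yl]acetate
Product: 19 tert-butyl 2-[(3S,7R)-3,7-dimethyl-5-methylidenecyclohept-1-en-1-yl]acetate
Conditions: Ph3PCH3Br, KOt-Bu, THF, 0 °C → rt
Reagents that add atoms: methyltriphenylphosphonium bromide, C[P+](c1ccccc1)(c1ccccc1)c1ccccc1.[Br-]
Why: Wittig methylenation of an unhindered dialkyl ketone; both stereocentres are β to the carbonyl and cannot epimerise by enolisation, and the hindered tert-butyl ester is inert to the ylide.

Step 14
Reactants: 19 tert-butyl 2-[(3S,7R)-3,7-dimethyl-5-methylidenecyclohept-1-en-1-yl]acetate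
Product: 20 tert-butyl 2-[(3S,5S,7R)-3,5,7-trimethyl-5-[(triethylsilyl)peroxy]cyclohept-1-en-1-yl]acetate
Conditions: Co(acac)2 (10 mol %), Et3SiH, O2 (1 atm), ClCH2CH2Cl, rt
Reagents that add atoms: dioxygen, O=O; triethylsilane, CC[SiH](CC)CC
Why: Mukaiyama–Isayama silylperoxidation: a cobalt hydride transfers a hydrogen atom to the CH2 terminus of the more accessible 1,1-disubstituted exocyclic alkene (the trisubstituted ring alkene reacts more slowly), the tertiary C6 radical captures O2 and the cobalt peroxide is silylated by the silane. The new centre (C6, ring C5) is set by the ring: with both methyls pseudoequatorial on one face, oxygen should enter along the axial direction of the opposite face, which is torsionally preferred and the only face left open when a methyl turns pseudoaxial, giving O–O trans to both methyls.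

Step 15
Reactants: 20 tert-butyl 2-[(3S,5S,7R)-3,5,7-trimethyl-5-[(triethylsilyl)peroxy]cyclohept-1-en-1-yl]acetate
Product: 22 tert-butyl (4R,6S,8S)-4,6,8-trimethyl-3,9-dioxo-6-[(triethylsilyl)peroxy]nonanoate, via methoxy hydroperoxide 21 (not isolated)
Conditions: O3, CH2Cl2/MeOH (4:1), −78 °C; then Me2S, −78 °C → rt
Reagents that add atoms: ozone, [O-][O+]=O
Why: Ozonolysis of the only remaining C=C bond removes the temporary C3=C9 bond and releases the C3 ketone (a β-keto ester) and the C9 aldehyde; the hindered silyl peroxide is inert to ozone and to the sulfide at low temperature, and 22 is used crude to protect the α-centres C4 and C8.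

Step 16
Reactants: 22 tert-butyl (4R,6S,8S)-4,6,8-trimethyl-3,9-dioxo-6-[(triethylsilyl)peroxy]nonanoate
Product: 23 tert-butyl (4R,6R,8S)-3-[(tert-butyldimethylsilyl)oxy]-4,6,8-trimethyl-9-oxo-6-[(triethylsilyl)peroxy]non-2-enoate
Conditions: t-BuMe2SiCl, imidazole, DMF, 0 °C
Reagents that add atoms: tert-butyldimethylsilyl chloride, CC(C)(C)[Si](C)(C)Cl
Why: O-Silylation of the 1,3-dicarbonyl unit, the only strongly enolised carbonyl, gives a β-silyloxy enoate and removes the acidic C2 protons, so that no enolate can form within reach of the O–O bond in step 18; the aldehyde is not enolised by imidazole at 0 °C, and C6 changes descriptor by CIP priority only.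

Step 17
Reactants: 24 (7-bromoheptyl)benzene
Product: 25 triphenyl(7-phenylheptyl)phosphonium bromide
Conditions: PPh3, MeCN, 82 °C
Reagents that add atoms: triphenylphosphine, c1ccc(cc1)P(c1ccccc1)c1ccccc1
Why: SN2 quaternisation of the phosphine by a primary bromide.

Step 18
Reactants: 23 tert-butyl (4R,6R,8S)-3-[(tert-butyldimethylsilyl)oxy]-4,6,8-trimethyl-9-oxo-6-[(triethylsilyl)peroxy]non-2-enoate; 25 triphenyl(7-phenylheptyl)phosphonium bromide
Product: 27 tert-butyl (4R,6S,8S,9Z)-3-[(tert-butyldimethylsilyl)oxy]-4,6,8-trimethyl-16-phenyl-6-[(triethylsilyl)peroxy]hexadeca-2,9-dienoate, via phosphonium ylide 26 (not isolated)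
Conditions: NaN(SiMe3)2, THF, 0 °C; then 23, −78 → 0 °C
Reagents that add atoms: none
Why: Wittig olefination with a non-stabilised ylide is fast at −78 °C and mainly Z (the geometry is irrelevant); the aldehyde is the only electrophile of that reactivity, the hindered tertiary silyl peroxide tolerates the ylide at low temperature, and the low temperature limits epimerisation at C8.

Step 19
Reactants: 27 tert-butyl (4R,6S,8S,9Z)-3-[(tert-butyldimethylsilyl)oxy]-4,6,8-trimethyl-16-phenyl-6-[(triethylsilyl)peroxy]hexadeca-2,9-dienoate
Product: 28 tert-butyl (4R,6S,8R)-3-[(tert-butyldimethylsilyl)oxy]-4,6,8-trimethyl-16-phenyl-6-[(triethylsilyl)peroxy]hexadec-2-enoate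
Conditions: KO2CN=NCO2K (excess), AcOH, CH2Cl2, 0 °C → rt
Reagents that add atoms: none
Why: Diimide reduction transfers two hydrogens in a concerted syn fashion to the unpolarised cis-disubstituted alkene; unlike catalytic hydrogenation it does not cleave O–O bonds, and it leaves the polarised trisubstituted enol ether alone (C8 becomes R by priority change only).

Step 20
Reactants: 28 tert-butyl (4R,6S,8R)-3-[(tert-butyldimethylsilyl)oxy]-4,6,8-trimethyl-16-phenyl-6-[(triethylsilyl)peroxy]hexadec-2-enoate
Product: 30 2-[(3S,4R,6S)-3-hydroxy-4,6-dimethyl-6-[(2R)-2-methyl-10-phenyldecyl]-1,2-dioxan-3-yl]acetic acid, via hemiketal tert-butyl ester 29 (not isolated)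
Conditions: CF3CO2H/CH2Cl2/H2O (10:10:1), 0 °C → rt
Reagents that add atoms: none
Why: Acidolysis removes the silyl group from the peroxide and from the enol ether; the hydroperoxide then adds 6-exo-trig to the C3 ketone, and the tert-butyl ester is cleaved last by alkyl–oxygen fission, so no base meets the hemiketal. The new centre C3 is set under thermodynamic control by ring–chain equilibration: axial anomeric OH and equatorial CH2CO2H on a chair fixed by the equatorial C4 methyl and the equatorial C6 chain, which is the (3S) isomer.

## Compound list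

1 | 4-benzyloxazolidin-2-one (single enantiomer; the SMILES of 1 and 3–5 omit the configuration of the auxiliary) | O=C1NC(Cc2ccccc2)CO1 | starting material
2 | (E)-but-2-enoyl chloride | C/C=C/C(Cl)=O | starting material
3 | lithium salt of 1 (lithium oxazolidinide) | [Li+].O=C1[N-]C(Cc2ccccc2)CO1 | intermediate (not isolated)
4 | 4-benzyl-3-[(E)-but-2-enoyl]oxazolidin-2-one | C/C=C/C(=O)N1C(Cc2ccccc2)COC1=O | intermediate
5 | 4-benzyl-3-[(S)-3-methylpent-4-enoyl]oxazolidin-2-one | C=C[C@@H](C)CC(=O)N1C(Cc2ccccc2)COC1=O | intermediate
6 | S-ethyl (S)-3-methylpent-4-enethioate | CCSC(=O)C[C@H](C)C=C | intermediate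
7 | methyl (R)-3-hydroxy-2-methylpropanoate | C[C@H](CO)C(=O)OC | starting material
8 | methyl (R)-3-[(tert-butyldimethylsilyl)oxy]-2-methylpropanoate | C[C@H](CO[Si](C)(C)C(C)(C)C)C(=O)OC | intermediate
9 | (R)-3-[(tert-butyldimethylsilyl)oxy]-N-methoxy-N,2-dimethylpropanamide | C[C@H](CO[Si](C)(C)C(C)(C)C)C(=O)N(C)OC | intermediate
10 | (R)-4-[(tert-butyldimethylsilyl)oxy]-3-methylbutan-2-one | C[C@H](CO[Si](C)(C)C(C)(C)C)C(C)=O | intermediate
11 | potassium (R)-4-[(tert-butyldimethylsilyl)oxy]-3-methylbut-1-en-2-olate | [K+].C[C@H](CO[Si](C)(C)C(C)(C)C)C(=C)[O-] | intermediate (not isolated)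
12 | (R)-4-[(tert-butyldimethylsilyl)oxy]-3-methylbut-1-en-2-yl trifluoromethanesulfonate | C[C@H](CO[Si](C)(C)C(C)(C)C)C(=C)OS(=O)(=O)C(F)(F)F | intermediate
13 | tert-butyl (S)-5-[(tert-butyldimethylsilyl)oxy]-4-methyl-3-methylidenepentanoate | C[C@H](CO[Si](C)(C)C(C)(C)C)C(=C)CC(=O)OC(C)(C)C | intermediate
14 | tert-butyl (S)-5-hydroxy-4-methyl-3-methylidenepentanoate | C[C@H](CO)C(=C)CC(=O)OC(C)(C)C | intermediate
15 | tert-butyl (S)-5-iodo-4-methyl-3-methylidenepentanoate | C[C@H](CI)C(=C)CC(=O)OC(C)(C)C | intermediate
16 | [(2S)-5-tert-butoxy-2-methyl-3-methylidene-5-oxopentyl]zinc iodide | C[C@H](C[Zn]I)C(=C)CC(=O)OC(C)(C)C | intermediate (not isolated)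
17 | tert-butyl (4R,8S)-4,8-dimethyl-3-methylidene-6-oxodec-9-enoate | C=C(CC(=O)OC(C)(C)C)[C@H](C)CC(=O)C[C@H](C)C=C | intermediate
18 | tert-butyl 2-[(3S,7R)-3,7-dimethyl-5-oxocyclohept-1-en-1-yl]acetate (methyls cis) | CC(C)(C)OC(=O)CC1=C[C@@H](C)CC(=O)C[C@H]1C | intermediate
19 | tert-butyl 2-[(3S,7R)-3,7-dimethyl-5-methylidenecyclohept-1-en-1-yl]acetate | CC(C)(C)OC(=O)CC1=C[C@@H](C)CC(=C)C[C@H]1C | intermediate
20 | tert-butyl 2-[(3S,5S,7R)-3,5,7-trimethyl-5-[(triethylsilyl)peroxy]cyclohept-1-en-1-yl]acetate (peroxide trans to both ring methyls at C3 and C7) | CC(C)(C)OC(=O)CC1=C[C@@H](C)C[C@](C)(OO[Si](CC)(CC)CC)C[C@H]1C | intermediate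
21 | tert-butyl (4R,6S,8S)-9-hydroperoxy-9-methoxy-4,6,8-trimethyl-3-oxo-6-[(triethylsilyl)peroxy]nonanoate (mixture at C9) | COC(OO)[C@@H](C)C[C@](C)(OO[Si](CC)(CC)CC)C[C@@H](C)C(=O)CC(=O)OC(C)(C)C | intermediate (not isolated)
22 | tert-butyl (4R,6S,8S)-4,6,8-trimethyl-3,9-dioxo-6-[(triethylsilyl)peroxy]nonanoate | C[C@H](C=O)C[C@](C)(OO[Si](CC)(CC)CC)C[C@@H](C)C(=O)CC(=O)OC(C)(C)C | intermediate
23 | tert-butyl (4R,6R,8S)-3-[(tert-butyldimethylsilyl)oxy]-4,6,8-trimethyl-9-oxo-6-[(triethylsilyl)peroxy]non-2-enoate | C[C@H](C=O)C[C@](C)(OO[Si](CC)(CC)CC)C[C@@H](C)C(O[Si](C)(C)C(C)(C)C)=CC(=O)OC(C)(C)C | intermediate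
24 | (7-bromoheptyl)benzene | BrCCCCCCCc1ccccc1 | starting material
25 | triphenyl(7-phenylheptyl)phosphonium bromide | [Br-].c1ccc(cc1)CCCCCCC[P+](c1ccccc1)(c1ccccc1)c1ccccc1 | intermediate
26 | triphenyl(7-phenylheptylidene)phosphorane | c1ccc(cc1)CCCCCCC=P(c1ccccc1)(c1ccccc1)c1ccccc1 | intermediate (not isolated)
27 | tert-butyl (4R,6S,8S,9Z)-3-[(tert-butyldimethylsilyl)oxy]-4,6,8-trimethyl-16-phenyl-6-[(triethylsilyl)peroxy]hexadeca-2,9-dienoate | C[C@H](/C=C\CCCCCCc1ccccc1)C[C@](C)(OO[Si](CC)(CC)CC)C[C@@H](C)C(O[Si](C)(C)C(C)(C)C)=CC(=O)OC(C)(C)C | intermediate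
28 | tert-butyl (4R,6S,8R)-3-[(tert-butyldimethylsilyl)oxy]-4,6,8-trimethyl-16-phenyl-6-[(triethylsilyl)peroxy]hexadec-2-enoate | C[C@H](CCCCCCCCc1ccccc1)C[C@](C)(OO[Si](CC)(CC)CC)C[C@@H](C)C(O[Si](C)(C)C(C)(C)C)=CC(=O)OC(C)(C)C | intermediate
29 | tert-butyl 2-[(3S,4R,6S)-3-hydroxy-4,6-dimethyl-6-[(2R)-2-methyl-10-phenyldecyl]-1,2-dioxan-3-yl]acetate | C[C@H](CCCCCCCCc1ccccc1)C[C@@]1(C)C[C@@H](C)[C@](O)(CC(=O)OC(C)(C)C)OO1 | intermediate (not isolated)
30 | 2-[(3S,4R,6S)-3-hydroxy-4,6-dimethyl-6-[(2R)-2-methyl-10-phenyldecyl]-1,2-dioxan-3-yl]acetic acid | C[C@H](CCCCCCCCc1ccccc1)C[C@@]1(C)C[C@@H](C)[C@](O)(CC(=O)O)OO1 | target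

## Step count and least certain steps

Total: 20 steps. Longest linear sequence: 16 steps (steps 4–16 and 18–20, from 7).

**Step 12 (key step).** The C9 ruthenium alkylidene may be held by the C6 ketone oxygen in a six-membered chelate and turn over slowly onto the hindered 1,1-disubstituted C3 alkene. Intermolecular metathesis of the vinyl groups, and hydride-induced migration of the vinyl double bond (which would erode C8), would then compete with ring closure. Fallback: remove the carbonyl before closing the ring. Setting out from 17, Wittig methylenation (Ph3PCH3Br, KOt-Bu, THF) would give tert-butyl (4R,8S)-4,8-dimethyl-3,6-dimethylidenedec-9-enoate F1. Its ring closure with the second-generation Hoveyda–Grubbs catalyst RuCl2(H2IMes)(=CH-C6H4-2-O-i-Pr) can only join C3 to C9, since any other pairing would be a cyclobutene, and comes back to the route at 19.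

**Step 14.** Poor facial selectivity in the capture of O2 is the main risk, because the planar tertiary radical is biased only by two methyl groups two atoms away. Hydrogen atom transfer to the ring alkene, or transannular addition of the peroxyl radical to C3=C9, may also intervene. Fallback: an ionic anti addition in place of radical capture. Setting out from 19, Hg(OAc)2 and concentrated H2O2 in THF at 0 °C would give tert-butyl 2-[(3S,5S,7R)-5-[(acetoxymercurio)methyl]-5-hydroperoxy-3,7-dimethylcyclohept-1-en-1-yl]acetate F2, formed by axial attack of H2O2 on a reversibly formed mercurinium ion. Alkaline NaBH4 would replace mercury by hydrogen to give tert-butyl 2-[(3S,5S,7R)-5-hydroperoxy-3,5,7-trimethylcyclohept-1-en-1-yl]acetate F3, and Et3SiCl/imidazole comes back to the route at 20.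

**Step 16.** Imidazole-promoted epimerisation of the α-branched aldehyde at C8, or incomplete silylation of the keto ester, would carry stereochemical or chemoselectivity losses into the olefination. Fallback: leave the keto ester unprotected and let the ylide act as its base. Setting out from 22, olefination with 2.2 equiv of ylide 26 at −78 °C (the first equivalent is consumed as the enolate) would give tert-butyl (4R,6S,8S,9Z)-4,6,8-trimethyl-3-oxo-16-phenyl-6-[(triethylsilyl)peroxy]hexadec-9-enoate F4. Acidolysis as in step 20 would give 2-[(3S,4R,6S)-3-hydroxy-4,6-dimethyl-6-[(2S,3Z)-2-methyl-10-phenyldec-3-en-1-yl]-1,2-dioxan-3-yl]acetic acid F5, and diimide reduction as in step 19 comes back to the route at 30.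

**Step 20.** The tert-butyl ester is the slowest of the three groups to fall, so the hemiketal stays in strong acid for some time. Acid-induced loss of water at C3, or cleavage starting from the protonated peroxide in the open hydroperoxy ketone form, may compete. Fallback: hold C3 as a methyl ketal during ester cleavage. Setting out from 28, catalytic HCl in MeOH at 0 °C would remove both silyl groups and trap the ring as tert-butyl 2-[(3S,4R,6S)-3-methoxy-4,6-dimethyl-6-[(2R)-2-methyl-10-phenyldecyl]-1,2-dioxan-3-yl]acetate F6, which cannot open to the hydroperoxy keto ester. Anhydrous CF3CO2H in CH2Cl2 at 0 °C would then give 2-[(3S,4R,6S)-3-methoxy-4,6-dimethyl-6-[(2R)-2-methyl-10-phenyldecyl]-1,2-dioxan-3-yl]acetic acid F7, and dilute aqueous HCl in MeCN would exchange OMe for OH and come back to the route at 30.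

## Further compounds

F1 | step 12 | tert-butyl (4R,8S)-4,8-dimethyl-3,6-dimethylidenedec-9-enoate | C=C(CC(=O)OC(C)(C)C)[C@H](C)CC(=C)C[C@H](C)C=C
F2 | step 14 | tert-butyl 2-[(3S,5S,7R)-5-[(acetoxymercurio)methyl]-5-hydroperoxy-3,7-dimethylcyclohept-1-en-1-yl]acetate | CC(C)(C)OC(=O)CC1=C[C@@H](C)C[C@](C[Hg]OC(C)=O)(OO)C[C@H]1C
F3 | step 14 | tert-butyl 2-[(3S,5S,7R)-5-hydroperoxy-3,5,7-trimethylcyclohept-1-en-1-yl]acetate | CC(C)(C)OC(=O)CC1=C[C@@H](C)C[C@](C)(OO)C[C@H]1C
F4 | step 16 | tert-butyl (4R,6S,8S,9Z)-4,6,8-trimethyl-3-oxo-16-phenyl-6-[(triethylsilyl)peroxy]hexadec-9-enoate | C[C@H](/C=C\CCCCCCc1ccccc1)C[C@](C)(OO[Si](CC)(CC)CC)C[C@@H](C)C(=O)CC(=O)OC(C)(C)C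
F5 | step 16 | 2-[(3S,4R,6S)-3-hydroxy-4,6-dimethyl-6-[(2S,3Z)-2-methyl-10-phenyldec-3-en-1-yl]-1,2-dioxan-3-yl]acetic acid | C[C@H](/C=C\CCCCCCc1ccccc1)C[C@@]1(C)C[C@@H](C)[C@](O)(CC(=O)O)OO1
F6 | step 20 | tert-butyl 2-[(3S,4R,6S)-3-methoxy-4,6-dimethyl-6-[(2R)-2-methyl-10-phenyldecyl]-1,2-dioxan-3-yl]acetate | C[C@H](CCCCCCCCc1ccccc1)C[C@@]1(C)C[C@@H](C)[C@](OC)(CC(=O)OC(C)(C)C)OO1
F7 | step 20 | 2-[(3S,4R,6S)-3-methoxy-4,6-dimethyl-6-[(2R)-2-methyl-10-phenyldecyl]-1,2-dioxan-3-yl]acetic acid | C[C@H](CCCCCCCCc1ccccc1)C[C@@]1(C)C[C@@H](C)[C@](OC)(CC(=O)O)OO1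
A1 | alternative 1 | methyl 2-[(3S,6S)-3-methoxy-4,6-dimethyl-6-[(2R)-2-methyl-10-phenyldecyl]-3,6-dihydro-1,2-dioxin-3-yl]acetate | C[C@H](CCCCCCCCc1ccccc1)C[C@@]1(C)C=C(C)[C@](OC)(CC(=O)OC)OO1
A2 | alternative 1 | methyl (3S)-3-{[(3S,5R)-3,5-dimethyl-13-phenyltridec-1-en-3-yl]peroxy}-3-methoxy-4-methylpent-4-enoate | C[C@H](CCCCCCCCc1ccccc1)C[C@@](C)(C=C)OO[C@@](OC)(CC(=O)OC)C(C)=C
A3 | alternative 2 | cis-3,6-dimethylcyclohept-4-en-1-one (meso) | O=C1C[C@H](C)C=C[C@H](C)C1
A4 | alternative 2 | 1,1,3,3-tetrabromopropan-2-one | O=C(C(Br)Br)C(Br)Br
A5 | alternative 2 | (2E,4E)-hexa-2,4-diene | C/C=C/C=C/C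
A6 | alternative 3 | methyl 2-[(3S,4R,6S)-3-hydroxy-4,6-dimethyl-6-[(2R)-2-methyl-10-phenyldecyl]-1,2-dioxan-3-yl]acetate | C[C@H](CCCCCCCCc1ccccc1)C[C@@]1(C)C[C@@H](C)[C@](O)(CC(=O)OC)OO1
A7 | alternative 3 | methyl 4-bromo-3-oxopentanoate | CC(Br)C(=O)CC(=O)OC
A8 | alternative 3 | (4R)-2,4-dimethyl-12-phenyldodec-1-ene | C=C(C)C[C@H](C)CCCCCCCCc1ccccc1
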